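**Plan**

- Retrosynthesis: after ester hydrolysis and desilylation, the oxirane bond O7–C1 and the ring bond C1–C6 are cut together. The oxirane C1–O7–C6 is fused α,β to the C2 ketone of the cyclohexenone, so C1 is an enolate carbon and C6 an aldehyde carbon; both rings open to an acyclic (Z)-α-bromo keto aldehyde.
- The chain is then cut at C3–heptenyl (Suzuki), the side-chain C=C (cross-metathesis), C2–C1 (Weinreb ketone synthesis), C4–CH2O (vinyl cuprate, later ozonolysed) and C2–C3 (acetylide acylation), back to an alkyne from (S)-glyceraldehyde acetonide.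
- Forward: C5/C6 unit → ynoate → tetrasubstituted bromo enoate → ketone → side chain → heptenyl → C1 bromide → C6 aldehyde. The carbocycle and then the oxirane close in one operation, and two deprotections finish.
- Stereochemistry: C5 comes from the chiral pool; the C3=C4 geometry from syn-carbocupration/bromination; the two (E)-alkenes from cross-metathesis and from the boronic acid; C6 and C1 are set from C5 in the ring-forming step.
- Numbering used throughout: C1 (oxirane carbon bearing the butenoate chain), C2 (ketone), C3 (heptenyl), C4 (hydroxymethyl), C5 (carbinol), C6 (oxirane CH), O7.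

Key step: step 14

Remark: the C1 bromide of 25 and 27 is carried as an epimer mixture, which is harmless because C1 becomes planar in the enolate of step 14; 1 (distilled before use), 9 and 16 are bought.

**Route**

Step 1
Reactants: 1 (S)-2,2-dimethyl-1,3-dioxolane-4-carbaldehyde; 2 dimethyl (1-diazo-2-oxopropyl)phosphonate
Product: 3 (4R)-4-ethynyl-2,2-dimethyl-1,3-dioxolane
Conditions: K2CO3, MeOH, 0 °C → rt
Reagents that add atoms: dimethyl (1-diazo-2-oxopropyl)phosphonate (2), CC(=O)C(=[N+]=[N-])P(=O)(OC)OC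
Why: Ohira–Bestmann (Seyferth–Gilbert) homologation turns the aldehyde into the terminal alkyne under carbonate conditions that should leave the α-alkoxy stereocentre, the later C5, untouched.

Step 2
Reactants: 3 (4R)-4-ethynyl-2,2-dimethyl-1,3-dioxolane
Product: 4 (2R)-but-3-yne-1,2-diol
Conditions: Amberlyst 15 (H+ form), MeOH, rt
Reagents that add atoms: none
Why: Acid-catalysed transacetalisation removes the isopropylidene group now, because a free C5 hydroxyl could not be tolerated later beside the (Z)-enoate or (Z)-enone (lactone or furan formation).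

Step 3
Reactants: 4 (2R)-but-3-yne-1,2-diol
Product: 5 (3R)-3,4-bis(triethylsilyloxy)but-1-yne
Conditions: Et3SiCl, imidazole, DMAP (cat.), CH2Cl2, 0 °C → rt
Reagents that add atoms: chlorotriethylsilane, CC[Si](Cl)(CC)CC
Why: Standard silyl ether formation on both hydroxyls; the primary and secondary triethylsilyl ethers can be told apart in step 13, and the C5 silyl ether later acts as the stereocontrolling group.

Step 4
Reactants: 5 (3R)-3,4-bis(triethylsilyloxy)but-1-yne; 6 methyl chloroformate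
Product: 8 methyl (4R)-4,5-bis(triethylsilyloxy)pent-2-ynoate, via lithium acetylide 7 (not isolated)
Conditions: n-BuLi, THF, −78 °C; then ClCO2Me, −78 → 0 °C
Reagents that add atoms: methyl chloroformate (6), COC(=O)Cl
Why: Deprotonation of the terminal alkyne and C-acylation of the lithium acetylide with a chloroformate is the standard route to 2-ynoates and installs C2.

Step 5
Reactants: 8 methyl (4R)-4,5-bis(triethylsilyloxy)pent-2-ynoate; 9 vinylmagnesium bromide
Product: 11 methyl (2E,4R)-2-bromo-3-ethenyl-4,5-bis(triethylsilyloxy)pent-2-enoate, via alkenylcuprate 10 (not isolated)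
Conditions: CH2=CHMgBr (2.2 equiv), CuBr·SMe2 (1.1 equiv), THF, −78 → −40 °C; 8 added at −78 °C; then NBS (2.5 equiv), THF, −78 °C
Reagents that add atoms: vinylmagnesium bromide (9), C=C[Mg]Br; N-bromosuccinimide, O=C1CCC(=O)N1Br
Why: Syn-carbocupration of the ynoate (conjugate addition of a divinylcuprate) puts vinyl on C4 and copper on C3 on the same side, and bromination of the alkenylcopper with retention should give the tetrasubstituted alkene with the ester cis to C5, the same isomer also being favoured if the allenoate form is brominated from the side of the smaller vinyl group.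

Step 6
Reactants: 11 methyl (2E,4R)-2-bromo-3-ethenyl-4,5-bis(triethylsilyloxy)pent-2-enoate
Product: 13 methyl (2E,4R)-2-bromo-3-(hydroxymethyl)-4,5-bis(triethylsilyloxy)pent-2-enoate, via formyl enoate 12 (not isolated)
Conditions: O3, CH2Cl2/MeOH, −78 °C; Me2S; then CeCl3·7H2O, NaBH4, −78 → 0 °C
Reagents that add atoms: ozone, [O-][O+]=O
Why: Ozonolysis should be selective for the monosubstituted vinyl group over the tetrasubstituted bromine- and ester-bearing alkene, and Luche 1,2-reduction of the enal gives the C4 hydroxymethyl group, which lies trans to the ester and cannot lactonise.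

Step 7
Reactants: 13 methyl (2E,4R)-2-bromo-3-(hydroxymethyl)-4,5-bis(triethylsilyloxy)pent-2-enoate
Product: 14 methyl (2E,4R)-2-bromo-3-[(tert-butyldimethylsilyloxy)methyl]-4,5-bis(triethylsilyloxy)pent-2-enoate
Conditions: t-BuMe2SiCl, imidazole, DMF, 0 °C → rt
Reagents that add atoms: tert-butyl(chloro)dimethylsilane, CC(C)(C)[Si](C)(C)Cl
Why: Silyl ether formation at the primary allylic alcohol, the tert-butyldimethylsilyl group being chosen because primary ethers of this kind survive the Swern conditions that cleave the primary triethylsilyl ether in step 13.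

Step 8
Reactants: 14 methyl (2E,4R)-2-bromo-3-[(tert-butyldimethylsilyloxy)methyl]-4,5-bis(triethylsilyloxy)pent-2-enoate
Product: 15 (2E,4R)-2-bromo-3-[(tert-butyldimethylsilyloxy)methyl]-N-methoxy-N-methyl-4,5-bis(triethylsilyloxy)pent-2-enamide
Conditions: MeNH(OMe)·HCl, i-PrMgCl (premixed), THF, −20 → 0 °C
Reagents that add atoms: N,O-dimethylhydroxylamine hydrochloride, CNOC.Cl
Why: Weinreb amide formation by aminolysis of the methyl ester with the chloromagnesium amide, which is formed before the ester is added so that the alkenyl bromide never meets free isopropyl Grignard reagent.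

Step 9
Reactants: 15 (2E,4R)-2-bromo-3-[(tert-butyldimethylsilyloxy)methyl]-N-methoxy-N-methyl-4,5-bis(triethylsilyloxy)pent-2-enamide; 16 but-3-enylmagnesium bromide
Product: 18 (6E,8R)-6-bromo-7-[(tert-butyldimethylsilyloxy)methyl]-8,9-bis(triethylsilyloxy)nona-1,6-dien-5-one, via magnesium hemiaminal 17 (not isolated)
Conditions: THF, −40 → 0 °C; aq. NH4Cl
Reagents that add atoms: but-3-enylmagnesium bromide (16), C=CCC[Mg]Br
Why: Weinreb ketone synthesis, in which the primary Grignard reagent adds once to give a stable chelate that releases the ketone on work-up, while bromine–magnesium exchange at the alkenyl bromide should not compete at this temperature.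

Step 10
Reactants: 18 (6E,8R)-6-bromo-7-[(tert-butyldimethylsilyloxy)methyl]-8,9-bis(triethylsilyloxy)nona-1,6-dien-5-one; 19 methyl methacrylate
Product: 20 methyl (2E,7E,9R)-7-bromo-8-[(tert-butyldimethylsilyloxy)methyl]-2-methyl-6-oxo-9,10-bis(triethylsilyloxy)deca-2,7-dienoate
Conditions: second-generation Hoveyda–Grubbs catalyst, RuCl2(H2IMes)(=CH-C6H4-2-O-i-Pr) (5 mol %), 19 (10 equiv), CH2Cl2, 40 °C
Reagents that add atoms: methyl methacrylate (19), C=C(C)C(=O)OC
Why: Olefin cross-metathesis of a terminal alkene with a 1,1-disubstituted acrylate should give the (E)-trisubstituted enoate under thermodynamic control, and it is run before the heptenyl group is present so that the ruthenium alkylidene finds no second alkene for a six-ring-closing metathesis.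

Step 11
Reactants: 20 methyl (2E,7E,9R)-7-bromo-8-[(tert-butyldimethylsilyloxy)methyl]-2-methyl-6-oxo-9,10-bis(triethylsilyloxy)deca-2,7-dienoate; 21 (E)-hept-1-en-1-ylboronic acid
Product: 22 methyl (2E,7Z,9R)-8-[(tert-butyldimethylsilyloxy)methyl]-7-[(1E)-hept-1-en-1-yl]-2-methyl-6-oxo-9,10-bis(triethylsilyloxy)deca-2,7-dienoate
Conditions: Pd(OAc)2 (5 mol %), SPhos (10 mol %), K3PO4, THF/H2O (10:1), 40 °C
Reagents that add atoms: (E)-hept-1-en-1-ylboronic acid (21), CCCCC/C=C/B(O)O
Why: Suzuki–Miyaura coupling of the activated α-bromo enone with the alkenylboronic acid proceeds with retention at both alkenes and places the (E)-heptenyl group on C3.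

Step 12
Reactants: 22 methyl (2E,7Z,9R)-8-[(tert-butyldimethylsilyloxy)methyl]-7-[(1E)-hept-1-en-1-yl]-2-methyl-6-oxo-9,10-bis(triethylsilyloxy)deca-2,7-dienoate
Product: 25 methyl (2E,5RS,7Z,9R)-5-bromo-8-[(tert-butyldimethylsilyloxy)methyl]-7-[(1E)-hept-1-en-1-yl]-2-methyl-6-oxo-9,10-bis(triethylsilyloxy)deca-2,7-dienoate, via lithium enolate 23 (not isolated), via silyl enol ether 24 (not isolated)
Conditions: LiN(SiMe3)2, THF, −78 °C; Me3SiCl; then NBS, THF, −78 °C
Reagents that add atoms: N-bromosuccinimide, O=C1CCC(=O)N1Br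
Why: Kinetic deprotonation occurs at C1, the only sp3 α-carbon of the ketone (C3 is sp2), and α-bromination of the derived silyl enol ether with N-bromosuccinimide is regiospecific.

Step 13
Reactants: 25 methyl (2E,5RS,7Z,9R)-5-bromo-8-[(tert-butyldimethylsilyloxy)methyl]-7-[(1E)-hept-1-en-1-yl]-2-methyl-6-oxo-9,10-bis(triethylsilyloxy)deca-2,7-dienoate
Product: 27 methyl (2E,5RS,7Z,9R)-5-bromo-8-[(tert-butyldimethylsilyloxy)methyl]-7-[(1E)-hept-1-en-1-yl]-2-methyl-6,10-dioxo-9-(triethylsilyloxy)deca-2,7-dienoate, via alkoxysulfonium chloride 26 (not isolated)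
Conditions: (COCl)2, DMSO, CH2Cl2, −78 → −40 °C; then i-Pr2NEt, −78 → −20 °C; used crude
Reagents that add atoms: none
Why: Under Swern conditions a primary triethylsilyl ether is cleaved and oxidised directly to the aldehyde (oxidative desilylation) while secondary triethylsilyl and primary tert-butyldimethylsilyl ethers are retained, and the hindered amine at low temperature should limit epimerisation at C5.

Step 14
Reactants: 27 methyl (2E,5RS,7Z,9R)-5-bromo-8-[(tert-butyldimethylsilyloxy)methyl]-7-[(1E)-hept-1-en-1-yl]-2-methyl-6,10-dioxo-9-(triethylsilyloxy)deca-2,7-dienoate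
Product: 30 methyl (2E)-4-[(1R,5R,6R)-4-[(tert-butyldimethylsilyloxy)methyl]-3-[(1E)-hept-1-en-1-yl]-2-oxo-5-(triethylsilyloxy)-7-oxabicyclo[4.1.0]hept-3-en-1-yl]-2-methylbut-2-enoate, via lithium bromo enolate 28 (not isolated), via bromohydrin alkoxide 29 (not isolated)
Conditions: LiN(SiMe3)2 (1.05 equiv), THF, −78 → 0 °C
Reagents that add atoms: none
Why: LiN(SiMe3)2 removes the C1 proton flanked by the ketone and bromine (C3 is sp2 and the hindered C5–H beside the aldehyde is kinetically slower), the bromo enolate 28 adds to the C6 aldehyde in a 6-(enolendo)-exo-trig aldol that closes the carbocycle, and the C6 alkoxide of 29 displaces bromide at C1 in a 3-exo-tet SN2 closure of the oxirane; the sequence is an intramolecular Darzens condensation of an α-halo ketone with an aldehyde. The (Z)-C3=C4 alkene holds C2 and C5 on the same side so that C1 can reach C6, and the bromine on C1 also blocks dehydration of the aldolate to a phenol-type product. C6 is set by C5: addition anti to the C5–O bond of the bulky silyl ether (polar Felkin–Anh arrangement) places the new C6–O bond cis to C5–OSiEt3. C1 is set by the closure itself, because an oxirane on a six-membered ring can only be cis-fused and only the aldolate with bromine anti to the alkoxide can close, which puts the side chain on the face opposite to O7. The selectivity needed is closure to the oxirane cis to C5–O ahead of the trans isomer, of HBr loss toward the side chain and of aldehyde enolisation; the aldolates can revert at 0 °C, closure of the trans isomer would force bromine and the silyloxy group into a syn-1,3-diaxial relation, and one equivalent of a hindered amide base at −78 °C should keep elimination and C5 epimerisation slow.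

Step 15
Reactants: 30 methyl (2E)-4-[(1R,5R,6R)-4-[(tert-butyldimethylsilyloxy)methyl]-3-[(1E)-hept-1-en-1-yl]-2-oxo-5-(triethylsilyloxy)-7-oxabicyclo[4.1.0]hept-3-en-1-yl]-2-methylbut-2-enoate
Product: 32 (2E)-4-[(1R,5R,6R)-4-[(tert-butyldimethylsilyloxy)methyl]-3-[(1E)-hept-1-en-1-yl]-2-oxo-5-(triethylsilyloxy)-7-oxabicyclo[4.1.0]hept-3-en-1-yl]-2-methylbut-2-enoic acid, via trimethylstannyl ester 31 (not isolated)
Conditions: Me3SnOH, ClCH2CH2Cl, 70 °C; cold 0.1 M HCl wash
Reagents that add atoms: trimethyltin hydroxide, C[Sn](C)(C)O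
Why: Ester hydrolysis with trimethyltin hydroxide is a mild, nearly neutral cleavage of methyl esters that should spare the base-sensitive epoxy ketone and both silyl ethers.

Step 16
Reactants: 32 (2E)-4-[(1R,5R,6R)-4-[(tert-butyldimethylsilyloxy)methyl]-3-[(1E)-hept-1-en-1-yl]-2-oxo-5-(triethylsilyloxy)-7-oxabicyclo[4.1.0]hept-3-en-1-yl]-2-methylbut-2-enoic acid
Product: 33 (2E)-4-[(1R,5R,6R)-3-[(1E)-hept-1-en-1-yl]-5-hydroxy-4-(hydroxymethyl)-2-oxo-7-oxabicyclo[4.1.0]hept-3-en-1-yl]-2-methylbut-2-enoic acid (CNP0332048.1)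
Conditions: HF·pyridine, pyridine, THF, 0 °C → rt; Me3SiOMe quench
Reagents that add atoms: none
Why: Buffered fluoride-mediated desilylation removes both silyl ethers without opening the oxirane, and because the C5 hydroxyl is cis to the oxirane a Payne rearrangement is not possible.

**Compound list**

1 | (S)-2,2-dimethyl-1,3-dioxolane-4-carbaldehyde | CC1(C)OC[C@H](O1)C=O | starting material
2 | dimethyl (1-diazo-2-oxopropyl)phosphonate | CC(=O)C(=[N+]=[N-])P(=O)(OC)OC | starting material
3 | (4R)-4-ethynyl-2,2-dimethyl-1,3-dioxolane | CC1(C)OC[C@H](O1)C#C | intermediate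
4 | (2R)-but-3-yne-1,2-diol | OC[C@H](O)C#C | intermediate
5 | (3R)-3,4-bis(triethylsilyloxy)but-1-yne | CC[Si](CC)(CC)OC[C@H](O[Si](CC)(CC)CC)C#C | intermediate
6 | methyl chloroformate | COC(=O)Cl | starting material
7 | lithium acetylide of 5 | CC[Si](CC)(CC)OC[C@H](O[Si](CC)(CC)CC)C#C[Li] | intermediate
8 | methyl (4R)-4,5-bis(triethylsilyloxy)pent-2-ynoate | CC[Si](CC)(CC)OC[C@H](O[Si](CC)(CC)CC)C#CC(=O)OC | intermediate
9 | vinylmagnesium bromide | C=C[Mg]Br | starting material
10 | bromomagnesium alkenyl(vinyl)cuprate from syn-addition to 8 (Cu on C3 cis to the new vinyl group on C4) | COC(=O)/C([Cu-]C=C)=C(/C=C)[C@@H](O[Si](CC)(CC)CC)CO[Si](CC)(CC)CC.[Mg+]Br | intermediate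
11 | methyl (2E,4R)-2-bromo-3-ethenyl-4,5-bis(triethylsilyloxy)pent-2-enoate | COC(=O)/C(Br)=C(/C=C)[C@@H](O[Si](CC)(CC)CC)CO[Si](CC)(CC)CC | intermediate
12 | methyl (2Z,4R)-2-bromo-3-formyl-4,5-bis(triethylsilyloxy)pent-2-enoate | COC(=O)/C(Br)=C(/C=O)[C@@H](O[Si](CC)(CC)CC)CO[Si](CC)(CC)CC | intermediate
13 | methyl (2E,4R)-2-bromo-3-(hydroxymethyl)-4,5-bis(triethylsilyloxy)pent-2-enoate | COC(=O)/C(Br)=C(/CO)[C@@H](O[Si](CC)(CC)CC)CO[Si](CC)(CC)CC | intermediate
14 | methyl (2E,4R)-2-bromo-3-[(tert-butyldimethylsilyloxy)methyl]-4,5-bis(triethylsilyloxy)pent-2-enoate | COC(=O)/C(Br)=C(/CO[Si](C)(C)C(C)(C)C)[C@@H](O[Si](CC)(CC)CC)CO[Si](CC)(CC)CC | intermediate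
15 | (2E,4R)-2-bromo-3-[(tert-butyldimethylsilyloxy)methyl]-N-methoxy-N-methyl-4,5-bis(triethylsilyloxy)pent-2-enamide | CON(C)C(=O)/C(Br)=C(/CO[Si](C)(C)C(C)(C)C)[C@@H](O[Si](CC)(CC)CC)CO[Si](CC)(CC)CC | intermediate
16 | but-3-enylmagnesium bromide | C=CCC[Mg]Br | starting material
17 | bromomagnesium salt of the tetrahedral adduct of 16 to 15 | C=CCCC(O[Mg]Br)(N(C)OC)/C(Br)=C(/CO[Si](C)(C)C(C)(C)C)[C@@H](O[Si](CC)(CC)CC)CO[Si](CC)(CC)CC | intermediate
18 | (6E,8R)-6-bromo-7-[(tert-butyldimethylsilyloxy)methyl]-8,9-bis(triethylsilyloxy)nona-1,6-dien-5-one | C=CCCC(=O)/C(Br)=C(/CO[Si](C)(C)C(C)(C)C)[C@@H](O[Si](CC)(CC)CC)CO[Si](CC)(CC)CC | intermediate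
19 | methyl methacrylate | C=C(C)C(=O)OC | starting material
20 | methyl (2E,7E,9R)-7-bromo-8-[(tert-butyldimethylsilyloxy)methyl]-2-methyl-6-oxo-9,10-bis(triethylsilyloxy)deca-2,7-dienoate | COC(=O)/C(C)=C/CCC(=O)/C(Br)=C(/CO[Si](C)(C)C(C)(C)C)[C@@H](O[Si](CC)(CC)CC)CO[Si](CC)(CC)CC | intermediate
21 | (E)-hept-1-en-1-ylboronic acid | CCCCC/C=C/B(O)O | starting material
22 | methyl (2E,7Z,9R)-8-[(tert-butyldimethylsilyloxy)methyl]-7-[(1E)-hept-1-en-1-yl]-2-methyl-6-oxo-9,10-bis(triethylsilyloxy)deca-2,7-dienoate | CCCCC/C=C/C(C(=O)CC/C=C(\C)C(=O)OC)=C(\CO[Si](C)(C)C(C)(C)C)[C@@H](O[Si](CC)(CC)CC)CO[Si](CC)(CC)CC | intermediate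
23 | lithium enolate of 22 (enolate C1=C2 in the route numbering) | CCCCC/C=C/C(C(O[Li])=CC/C=C(\C)C(=O)OC)=C(\CO[Si](C)(C)C(C)(C)C)[C@@H](O[Si](CC)(CC)CC)CO[Si](CC)(CC)CC | intermediate
24 | trimethylsilyl enol ether of 22 | CCCCC/C=C/C(C(O[Si](C)(C)C)=CC/C=C(\C)C(=O)OC)=C(\CO[Si](C)(C)C(C)(C)C)[C@@H](O[Si](CC)(CC)CC)CO[Si](CC)(CC)CC | intermediate
25 | methyl (2E,5RS,7Z,9R)-5-bromo-8-[(tert-butyldimethylsilyloxy)methyl]-7-[(1E)-hept-1-en-1-yl]-2-methyl-6-oxo-9,10-bis(triethylsilyloxy)deca-2,7-dienoate | CCCCC/C=C/C(C(=O)C(Br)C/C=C(\C)C(=O)OC)=C(\CO[Si](C)(C)C(C)(C)C)[C@@H](O[Si](CC)(CC)CC)CO[Si](CC)(CC)CC | intermediate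
26 | dimethyl(alkoxy)sulfonium chloride formed at the C6 oxygen of 25 | CCCCC/C=C/C(C(=O)C(Br)C/C=C(\C)C(=O)OC)=C(\CO[Si](C)(C)C(C)(C)C)[C@@H](O[Si](CC)(CC)CC)CO[S+](C)C.[Cl-] | intermediate
27 | methyl (2E,5RS,7Z,9R)-5-bromo-8-[(tert-butyldimethylsilyloxy)methyl]-7-[(1E)-hept-1-en-1-yl]-2-methyl-6,10-dioxo-9-(triethylsilyloxy)deca-2,7-dienoate | CCCCC/C=C/C(C(=O)C(Br)C/C=C(\C)C(=O)OC)=C(\CO[Si](C)(C)C(C)(C)C)[C@@H](O[Si](CC)(CC)CC)C=O | intermediate
28 | lithium bromo enolate of 27 | CCCCC/C=C/C(C(O[Li])=C(Br)C/C=C(\C)C(=O)OC)=C(\CO[Si](C)(C)C(C)(C)C)[C@@H](O[Si](CC)(CC)CC)C=O | intermediate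
29 | lithium alkoxide of the cyclised bromohydrin (C6–O cis to C5–OSiEt3, C1–Br anti to C6–O) | CCCCC/C=C/C1=C(CO[Si](C)(C)C(C)(C)C)[C@@H](O[Si](CC)(CC)CC)[C@@H](O[Li])[C@@](Br)(C/C=C(\C)C(=O)OC)C1=O | intermediate
30 | methyl (2E)-4-[(1R,5R,6R)-4-[(tert-butyldimethylsilyloxy)methyl]-3-[(1E)-hept-1-en-1-yl]-2-oxo-5-(triethylsilyloxy)-7-oxabicyclo[4.1.0]hept-3-en-1-yl]-2-methylbut-2-enoate | CCCCC/C=C/C1=C(CO[Si](C)(C)C(C)(C)C)[C@@H](O[Si](CC)(CC)CC)[C@H]2O[C@@]2(C/C=C(\C)C(=O)OC)C1=O | intermediate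
31 | trimethylstannyl ester of 32 | CCCCC/C=C/C1=C(CO[Si](C)(C)C(C)(C)C)[C@@H](O[Si](CC)(CC)CC)[C@H]2O[C@@]2(C/C=C(\C)C(=O)O[Sn](C)(C)C)C1=O | intermediate
32 | (2E)-4-[(1R,5R,6R)-4-[(tert-butyldimethylsilyloxy)methyl]-3-[(1E)-hept-1-en-1-yl]-2-oxo-5-(triethylsilyloxy)-7-oxabicyclo[4.1.0]hept-3-en-1-yl]-2-methylbut-2-enoic acid | CCCCC/C=C/C1=C(CO[Si](C)(C)C(C)(C)C)[C@@H](O[Si](CC)(CC)CC)[C@H]2O[C@@]2(C/C=C(\C)C(=O)O)C1=O | intermediate
33 | (2E)-4-[(1R,5R,6R)-3-[(1E)-hept-1-en-1-yl]-5-hydroxy-4-(hydroxymethyl)-2-oxo-7-oxabicyclo[4.1.0]hept-3-en-1-yl]-2-methylbut-2-enoic acid | CCCCC/C=C/C1=C(CO)[C@@H](O)[C@H]2O[C@@]2(C/C=C(\C)C(=O)O)C1=O | target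

**Count and risks**

Total steps: 16. Longest linear sequence: 16 steps (1 → 33).

Most likely to fail, with fallbacks:

1. Step 14 (ring-forming cascade). The aldol addition may show poor facial selectivity at C6, the base may enolise the aldehyde and erode C5, or HBr may be lost toward the side chain before the ring closes. The fallback sets out from 25 and generates the bromo enolate reductively instead of by deprotonation. A second enol silylation and bromination (LiN(SiMe3)2, Me3SiCl, then N-bromosuccinimide) would give the gem-dibromo ketone F1. Swern oxidative desilylation as in step 13 would give the dibromo keto aldehyde F2. SmI2 in THF at −78 °C would then effect an intramolecular Reformatsky-type aldol without any base, giving the bromohydrin F3. F3 would be isolated, separated from unproductive diastereomers, and closed with DBU in CH2Cl2 at 0 °C, which comes back to the route at 30.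

2. Step 13 (oxidative desilylation). Cleavage of the primary triethylsilyl ether may be incomplete or unselective, or the amine stage may epimerise C5 or trigger HBr loss from the α-bromo ketone. The fallback sets out from 25 and separates deprotection from oxidation. HF·pyridine buffered with pyridine in THF at 0 °C would remove only the primary triethylsilyl group to give the primary alcohol F4. Dess–Martin periodinane with NaHCO3 in CH2Cl2 at 0 °C, an amine-free oxidation, would then come back to the route at 27.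

3. Step 8 (Weinreb amide formation). Acyl substitution at the ester, which is flanked by bromine and the cis C5 substituent, may be sluggish, and the same crowding could later favour loss of the N-methoxy group over Grignard addition. The fallback sets out from 14 and builds the ketone through the aldehyde oxidation level. i-Bu2AlH in CH2Cl2 at −78 °C would give the allylic alcohol F5, and MnO2 in CH2Cl2 the enal F6. Addition of 16 in THF at −78 °C would give the secondary alcohol F7 as an epimer mixture. Dess–Martin periodinane would then come back to the route at 18.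

Further compounds
F1 | step 14 | methyl (2E,7Z,9R)-5,5-dibromo-8-[(tert-butyldimethylsilyloxy)methyl]-7-[(1E)-hept-1-en-1-yl]-2-methyl-6-oxo-9,10-bis(triethylsilyloxy)deca-2,7-dienoate | CCCCC/C=C/C(C(=O)C(Br)(Br)C/C=C(\C)C(=O)OC)=C(\CO[Si](C)(C)C(C)(C)C)[C@@H](O[Si](CC)(CC)CC)CO[Si](CC)(CC)CC
F2 | step 14 | methyl (2E,7Z,9R)-5,5-dibromo-8-[(tert-butyldimethylsilyloxy)methyl]-7-[(1E)-hept-1-en-1-yl]-2-methyl-6,10-dioxo-9-(triethylsilyloxy)deca-2,7-dienoate | CCCCC/C=C/C(C(=O)C(Br)(Br)C/C=C(\C)C(=O)OC)=C(\CO[Si](C)(C)C(C)(C)C)[C@@H](O[Si](CC)(CC)CC)C=O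
F3 | step 14 | cyclised bromohydrin, the free alcohol of 29 (C6–OH cis to C5–OSiEt3, C1–Br anti to C6–OH) | CCCCC/C=C/C1=C(CO[Si](C)(C)C(C)(C)C)[C@@H](O[Si](CC)(CC)CC)[C@@H](O)[C@@](Br)(C/C=C(\C)C(=O)OC)C1=O
F4 | step 13 | methyl (2E,5RS,7Z,9R)-5-bromo-8-[(tert-butyldimethylsilyloxy)methyl]-7-[(1E)-hept-1-en-1-yl]-10-hydroxy-2-methyl-6-oxo-9-(triethylsilyloxy)deca-2,7-dienoate | CCCCC/C=C/C(C(=O)C(Br)C/C=C(\C)C(=O)OC)=C(\CO[Si](C)(C)C(C)(C)C)[C@@H](O[Si](CC)(CC)CC)CO
F5 | step 8 | (2E,4R)-2-bromo-3-[(tert-butyldimethylsilyloxy)methyl]-4,5-bis(triethylsilyloxy)pent-2-en-1-ol | OC/C(Br)=C(/CO[Si](C)(C)C(C)(C)C)[C@@H](O[Si](CC)(CC)CC)CO[Si](CC)(CC)CC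
F6 | step 8 | (2E,4R)-2-bromo-3-[(tert-butyldimethylsilyloxy)methyl]-4,5-bis(triethylsilyloxy)pent-2-enal | O=C/C(Br)=C(/CO[Si](C)(C)C(C)(C)C)[C@@H](O[Si](CC)(CC)CC)CO[Si](CC)(CC)CC
F7 | step 8 | (5RS,6E,8R)-6-bromo-7-[(tert-butyldimethylsilyloxy)methyl]-8,9-bis(triethylsilyloxy)nona-1,6-dien-5-ol | C=CCCC(O)/C(Br)=C(/CO[Si](C)(C)C(C)(C)C)[C@@H](O[Si](CC)(CC)CC)CO[Si](CC)(CC)CC
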